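**Strategy.** Ring C (O1–C2–C3–C4(=O)–C4a=C8a) is a β-aryloxy ketone: its O1–C2–C3–C4 segment is a masked β-lactone and its C4a=C8a edge an ortho-fluoroaryl anion. The route therefore makes the (S)-4-aryl-oxetan-2-one that carries ring B (stereocentre from asymmetric transfer hydrogenation) and expands it by two atoms: the ring A aryllithium opens the lactone at the acyl carbon (C4–C4a bond), and the liberated C2 alkoxide displaces the ortho fluoride (O1–C8a bond). One flask thus converts the four-membered lactone into the six-membered chromanone, joins both halves and carries C2 through untouched; acid removal of three MOM groups ends the synthesis.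

Key step: step 11

Remark: the SMILES encodes the (2S)-flavanone (CIP order at C2: O1 > aryl > C3 > H, unchanged from 14 to 20); chromanone numbering (O1 to C8a) is used for the corresponding atoms of all precursors, and 7 is taken as a purchasable MOM ether.

**Ring A fragment**

Step 1
Reactants: 1 5-fluorobenzene-1,3-diol
Product: 2 1-fluoro-3,5-bis(methoxymethoxy)benzene
Conditions: MOMCl, i-Pr2NEt, CH2Cl2, 0 °C to rt
Reagents that add atoms: chloromethyl methyl ether, COCCl
Why: Williamson-type O-alkylation of both phenols gives acetal ethers that tolerate the organolithium steps and can be removed together by acid at the end.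

Step 2
Reactants: 2 1-fluoro-3,5-bis(methoxymethoxy)benzene
Product: 3 2,4-dibromo-3-fluoro-1,5-bis(methoxymethoxy)benzene
Conditions: NBS (2.1 equiv), MeCN, 0 °C to rt
Reagents that add atoms: N-bromosuccinimide, O=C1CCC(=O)N1Br
Why: Electrophilic aromatic bromination should enter the two equivalent positions ortho to fluorine, each para to one alkoxy group and ortho to the other, whereas the position between the two OMOM groups is the most hindered (compare the 4,6-dibromination of resorcinol diethers).

Step 3
Reactants: 3 2,4-dibromo-3-fluoro-1,5-bis(methoxymethoxy)benzene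
Product: 6 1-bromo-2-fluoro-4,6-bis(methoxymethoxy)-3-(3-methylbut-2-en-1-yl)benzene, via aryllithium 4 (not isolated), via arylcopper 5 (not isolated)
Conditions: n-BuLi (1.0 equiv), THF, −78 °C; CuBr·SMe2, −78 to −40 °C; prenyl bromide, −78 to 0 °C
Reagents that add atoms: prenyl bromide (1-bromo-3-methylbut-2-ene), CC(C)=CCBr
Why: Bromine–lithium exchange at one of the two equivalent bromides (kept at −78 °C, where an ortho-fluoroaryllithium does not lose LiF), transmetalation to copper and copper-mediated allylic substitution of prenyl bromide at its primary carbon install the C8 prenyl group and keep the second bromide for step 11.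

**Ring B fragment**

Step 4
Reactants: 7 1-bromo-4-(methoxymethoxy)benzene; 8 2-methylpropanal
Product: 9 2-[4-(methoxymethoxy)phenyl]-2-methylpropanal
Conditions: Pd(OAc)2, rac-BINAP, Cs2CO3, 1,4-dioxane, 80 °C (sealed vessel, excess 8)
Reagents that add atoms: none
Why: Palladium-catalysed α-arylation of the α-branched aldehyde through its caesium enolate forms the quaternary benzylic carbon of the 1,1-dimethylallyl group, and the product has no α-hydrogen left, so it cannot be arylated twice or enolised.

Step 5
Reactants: 9 2-[4-(methoxymethoxy)phenyl]-2-methylpropanal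
Product: 10 1-(methoxymethoxy)-4-(2-methylbut-3-en-2-yl)benzene
Conditions: Ph3PCH3Br, KOt-Bu, THF, 0 °C to rt
Reagents that add atoms: methyltriphenylphosphonium bromide, C[P+](c1ccccc1)(c1ccccc1)c1ccccc1.[Br-]
Why: Wittig methylenation of the non-enolisable aldehyde with Ph3P=CH2 made in the flask gives the terminal vinyl group of the 1,1-dimethylallyl unit.

Step 6
Reactants: 10 1-(methoxymethoxy)-4-(2-methylbut-3-en-2-yl)benzene
Product: 12 1-[2-(methoxymethoxy)-5-(2-methylbut-3-en-2-yl)phenyl]ethan-1-one, via aryllithium 11 (not isolated)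
Conditions: n-BuLi, TMEDA, Et2O, 0 °C; then MeC(O)N(OMe)Me, −78 to 0 °C; aqueous work-up
Reagents that add atoms: N-methoxy-N-methylacetamide, CC(=O)N(C)OC
Why: Directed ortho-metalation by the coordinating MOM ether (both ortho positions are equivalent) followed by Weinreb ketone synthesis, which stops at the ketone stage, places the two-carbon unit that becomes C2 and C3 ortho to the protected phenol.

Step 7
Reactants: 12 1-[2-(methoxymethoxy)-5-(2-methylbut-3-en-2-yl)phenyl]ethan-1-one
Product: 13 ethyl 3-[2-(methoxymethoxy)-5-(2-methylbut-3-en-2-yl)phenyl]-3-oxopropanoate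
Conditions: NaH, (EtO)2CO, THF, 65 °C; then AcOH
Reagents that add atoms: diethyl carbonate, CCOC(=O)OCC
Why: Crossed Claisen condensation of the methyl ketone enolate with the non-enolisable diethyl carbonate, driven by deprotonation of the β-keto ester, adds the carbon that becomes C4.

Step 8
Reactants: 13 ethyl 3-[2-(methoxymethoxy)-5-(2-methylbut-3-en-2-yl)phenyl]-3-oxopropanoate
Product: 14 ethyl (3S)-3-hydroxy-3-[2-(methoxymethoxy)-5-(2-methylbut-3-en-2-yl)phenyl]propanoate
Conditions: RuCl(p-cymene)[(S,S)-TsDPEN] (1 mol %), HCO2H/Et3N (5:2), 30 °C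
Reagents that add atoms: none
Why: Noyori-type asymmetric transfer hydrogenation of the aryl ketone sets C2, because the CH/π contact between the aryl group and the p-cymene ligand of the (S,S)-catalyst directs hydride to the face that gives the (S)-carbinol (as acetophenone gives (S)-1-phenylethanol), while the isolated alkene and the MOM ether are inert.

Step 9
Reactants: 14 ethyl (3S)-3-hydroxy-3-[2-(methoxymethoxy)-5-(2-methylbut-3-en-2-yl)phenyl]propanoate
Product: 15 (3S)-3-hydroxy-3-[2-(methoxymethoxy)-5-(2-methylbut-3-en-2-yl)phenyl]propanoic acid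
Conditions: LiOH, THF/H2O, 0 °C to rt; then 0.5 M HCl, 0 °C, to pH 3
Reagents that add atoms: lithium hydroxide, [Li+].[OH-]
Why: Saponification of the ethyl ester under cold conditions that avoid retro-aldol cleavage, followed by brief mild acidification that the MOM ether tolerates, gives the β-hydroxy acid with the stereocentre unchanged.

Step 10
Reactants: 15 (3S)-3-hydroxy-3-[2-(methoxymethoxy)-5-(2-methylbut-3-en-2-yl)phenyl]propanoic acid
Product: 16 (4S)-4-[2-(methoxymethoxy)-5-(2-methylbut-3-en-2-yl)phenyl]oxetan-2-one
Conditions: PhSO2Cl, pyridine, 0 °C; cold work-up, used at once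
Reagents that add atoms: none
Why: β-Lactonisation by carboxyl activation with PhSO2Cl and 4-exo-trig attack of the hydroxyl group on the activated acyl carbon leaves the C–O bond at the stereocentre intact, so (S) is retained, and the lactone is kept cold because its electron-rich aryl group favours ionisation and loss of CO2.

**Union and completion**

Step 11
Reactants: 6 1-bromo-2-fluoro-4,6-bis(methoxymethoxy)-3-(3-methylbut-2-en-1-yl)benzene; 16 (4S)-4-[2-(methoxymethoxy)-5-(2-methylbut-3-en-2-yl)phenyl]oxetan-2-one
Product: 19 (2S)-5,7-bis(methoxymethoxy)-2-[2-(methoxymethoxy)-5-(2-methylbut-3-en-2-yl)phenyl]-8-(3-methylbut-2-en-1-yl)-2,3-dihydro-4H-chromen-4-one, via aryllithium 17 (not isolated), via lithium keto alkoxide 18 (not isolated)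
Conditions: 6, t-BuLi (2.0 equiv), THF, −78 °C; cannulate into 16, THF, −78 °C; then DMPU, −78 to 0 °C; aq NH4Cl
Reagents that add atoms: none
Why: Proposed new method: the hard aryllithium 17 should attack the strained lactone carbonyl with acyl–oxygen cleavage (the known opening of β-lactones at the acyl carbon by organolithium, lithium amide and lithiated phosphonate nucleophiles) to give the di-ortho-substituted aryl ketone 18, whose C2 lithium alkoxide, once DMPU loosens the lithium chelate, should displace the fluoride at C8a by intramolecular SNAr ortho to the carbonyl group (the reaction type that closes chromanones, chromones and xanthones from 2-fluoroaryl ketones), so that C4a and C8a are inserted into the C4–O1 bond of the four-membered ring; the closest known analogue of the overall change is the insertion of arynes into the acyl C–O bond of carboxylic acids. Ring C closes by addition–elimination at C8a, formally a 6-endo-trig attack of O1 on the C8a=C4a–C4=O vinylogous acceptor followed by loss of fluoride. No stereocentre is formed, and because the C2–O1 bond of 16 is never broken the (S) configuration is carried over unchanged. The step needs acyl attack instead of α-deprotonation or alkyl–oxygen attack (secured by the hard aryllithium at −78 °C and inverse addition), a single addition (the ketone of 18 is flanked by F and OMOM and resists a second hindered aryllithium), and ring closure faster than retro-aldol cleavage of 18 (fluoride ortho to the carbonyl, both alkoxy groups meta to C8a, low temperature).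

Step 12
Reactants: 19 (2S)-5,7-bis(methoxymethoxy)-2-[2-(methoxymethoxy)-5-(2-methylbut-3-en-2-yl)phenyl]-8-(3-methylbut-2-en-1-yl)-2,3-dihydro-4H-chromen-4-one
Product: 20 (2S)-5,7-dihydroxy-2-[2-hydroxy-5-(2-methylbut-3-en-2-yl)phenyl]-8-(3-methylbut-2-en-1-yl)-2,3-dihydro-4H-chromen-4-one
Conditions: 3 M aq HCl, MeOH, 45 °C
Reagents that add atoms: none
Why: Acid-catalysed acetal exchange in methanol (MOM ether cleavage) frees the three phenols, the flavanone should not ring-open or racemise at C2 under mild acid, and the moderate temperature is chosen to avoid addition of the C7 phenol to the prenyl alkene.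

**Compound list**

1 | 5-fluorobenzene-1,3-diol | Oc1cc(O)cc(F)c1 | starting material
2 | 1-fluoro-3,5-bis(methoxymethoxy)benzene | COCOc1cc(F)cc(OCOC)c1 | intermediate
3 | 2,4-dibromo-3-fluoro-1,5-bis(methoxymethoxy)benzene | COCOc1cc(OCOC)c(Br)c(F)c1Br | intermediate
4 | aryllithium: [3-bromo-2-fluoro-4,6-bis(methoxymethoxy)phenyl]lithium | [Li]c1c(F)c(Br)c(OCOC)cc1OCOC | intermediate
5 | arylcopper: [3-bromo-2-fluoro-4,6-bis(methoxymethoxy)phenyl]copper | [Cu]c1c(F)c(Br)c(OCOC)cc1OCOC | intermediate
6 | 1-bromo-2-fluoro-4,6-bis(methoxymethoxy)-3-(3-methylbut-2-en-1-yl)benzene | COCOc1cc(OCOC)c(CC=C(C)C)c(F)c1Br | intermediate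
7 | 1-bromo-4-(methoxymethoxy)benzene | COCOc1ccc(Br)cc1 | starting material
8 | 2-methylpropanal | CC(C)C=O | starting material
9 | 2-[4-(methoxymethoxy)phenyl]-2-methylpropanal | COCOc1ccc(cc1)C(C)(C)C=O | intermediate
10 | 1-(methoxymethoxy)-4-(2-methylbut-3-en-2-yl)benzene | COCOc1ccc(cc1)C(C)(C)C=C | intermediate
11 | aryllithium: [2-(methoxymethoxy)-5-(2-methylbut-3-en-2-yl)phenyl]lithium | [Li]c1cc(ccc1OCOC)C(C)(C)C=C | intermediate
12 | 1-[2-(methoxymethoxy)-5-(2-methylbut-3-en-2-yl)phenyl]ethan-1-one | CC(=O)c1cc(ccc1OCOC)C(C)(C)C=C | intermediate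
13 | ethyl 3-[2-(methoxymethoxy)-5-(2-methylbut-3-en-2-yl)phenyl]-3-oxopropanoate | CCOC(=O)CC(=O)c1cc(ccc1OCOC)C(C)(C)C=C | intermediate
14 | ethyl (3S)-3-hydroxy-3-[2-(methoxymethoxy)-5-(2-methylbut-3-en-2-yl)phenyl]propanoate | CCOC(=O)C[C@H](O)c1cc(ccc1OCOC)C(C)(C)C=C | intermediate
15 | (3S)-3-hydroxy-3-[2-(methoxymethoxy)-5-(2-methylbut-3-en-2-yl)phenyl]propanoic acid | OC(=O)C[C@H](O)c1cc(ccc1OCOC)C(C)(C)C=C | intermediate
16 | (4S)-4-[2-(methoxymethoxy)-5-(2-methylbut-3-en-2-yl)phenyl]oxetan-2-one | O=C1C[C@@H](c2cc(ccc2OCOC)C(C)(C)C=C)O1 | intermediate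
17 | aryllithium: [2-fluoro-4,6-bis(methoxymethoxy)-3-(3-methylbut-2-en-1-yl)phenyl]lithium | [Li]c1c(F)c(CC=C(C)C)c(OCOC)cc1OCOC | intermediate
18 | lithium keto alkoxide: lithium (1S)-3-[2-fluoro-4,6-bis(methoxymethoxy)-3-(3-methylbut-2-en-1-yl)phenyl]-1-[2-(methoxymethoxy)-5-(2-methylbut-3-en-2-yl)phenyl]-3-oxopropan-1-olate | [Li+].[O-][C@@H](CC(=O)c1c(F)c(CC=C(C)C)c(OCOC)cc1OCOC)c1cc(ccc1OCOC)C(C)(C)C=C | intermediate
19 | (2S)-5,7-bis(methoxymethoxy)-2-[2-(methoxymethoxy)-5-(2-methylbut-3-en-2-yl)phenyl]-8-(3-methylbut-2-en-1-yl)-2,3-dihydro-4H-chromen-4-one | C=CC(C)(C)c1ccc(OCOC)c([C@@H]2CC(=O)c3c(OCOC)cc(OCOC)c(CC=C(C)C)c3O2)c1 | intermediate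
20 | (2S)-5,7-dihydroxy-2-[2-hydroxy-5-(2-methylbut-3-en-2-yl)phenyl]-8-(3-methylbut-2-en-1-yl)-2,3-dihydro-4H-chromen-4-one | C=CC(C)(C)c1ccc(O)c([C@@H]2CC(=O)c3c(O)cc(O)c(CC=C(C)C)c3O2)c1 | target

**Count**

Total steps: 12. Longest linear sequence: 9 steps (7 to 20, steps 4 to 12); the ring A branch (steps 1 to 3) joins at step 11.

**Steps most likely to fail**

1. Step 11 (proposed new method). The aryllithium may deprotonate the lactone or add twice, and the lithium aldolate may undergo retro-aldol cleavage and re-addition (loss of material and of enantiomeric purity) before fluoride is displaced. Fallback by known chemistry, setting out from 14 and 6 and returning at 19: ester 14 is converted with MeNHOMe·HCl and i-PrMgCl (THF, −20 °C) into the Weinreb amide (3S)-3-hydroxy-N-methoxy-N-methyl-3-[2-(methoxymethoxy)-5-(2-methylbut-3-en-2-yl)phenyl]propanamide F1, which is silylated (TESCl, imidazole, DMF) to its triethylsilyl ether (3S)-N-methoxy-N-methyl-3-[2-(methoxymethoxy)-5-(2-methylbut-3-en-2-yl)phenyl]-3-(triethylsilyloxy)propanamide F2. Aryllithium 17, made from 6 as in step 11, then gives by Weinreb ketone synthesis the β-silyloxy ketone (3S)-1-[2-fluoro-4,6-bis(methoxymethoxy)-3-(3-methylbut-2-en-1-yl)phenyl]-3-[2-(methoxymethoxy)-5-(2-methylbut-3-en-2-yl)phenyl]-3-(triethylsilyloxy)propan-1-one F3, without over-addition and without a free aldolate. TBAF (THF, 0 °C) finally unmasks the alkoxide, which should close by intramolecular SNAr to 19.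

2. Step 10. Ionisation of the benzylic C–O bond of the electron-rich 4-aryl-β-lactone during the pyridine-mediated closure, work-up or chromatography may lead to loss of CO2 or to oligoester formation. Fallback setting out from 10 and returning at 16: ortho-lithiation of 10 (via 11) and a DMF quench give the aldehyde 2-(methoxymethoxy)-5-(2-methylbut-3-en-2-yl)benzaldehyde F4. A cinchona alkaloid and LiClO4 co-catalysed ketene–aldehyde [2+2] cycloaddition (acetyl chloride, i-Pr2NEt, O-trimethylsilylquinidine, CH2Cl2/Et2O, −78 °C) then forms 16 directly at low temperature, and the cold filtered solution is used at once in step 11. The sense of induction is checked by ethanolysis to 14, and O-trimethylsilylquinine is used instead should the opposite enantiomer form.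

3. Step 3. Loss of LiF from the aryllithium (aryne formation), bromine scrambling or double exchange, and partial attack at the tertiary carbon of prenyl bromide may erode the mono-prenylation. Fallback setting out from 3 and returning at 6, with no new compound: mono-selective, α-selective Suzuki–Miyaura coupling of 3 with 3-methylbut-2-enylboronic acid pinacol ester (0.9 equiv), catalysed by [1,3-bis(2,6-di(pentan-3-yl)phenyl)imidazol-2-ylidene](3-chloropyridine)PdCl2 with KOH in THF at 65 °C; unreacted 3 is recycled.

**Further compounds**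

F1 | step 11 | (3S)-3-hydroxy-N-methoxy-N-methyl-3-[2-(methoxymethoxy)-5-(2-methylbut-3-en-2-yl)phenyl]propanamide | CON(C)C(=O)C[C@H](O)c1cc(ccc1OCOC)C(C)(C)C=C
F2 | step 11 | (3S)-N-methoxy-N-methyl-3-[2-(methoxymethoxy)-5-(2-methylbut-3-en-2-yl)phenyl]-3-(triethylsilyloxy)propanamide | CC[Si](CC)(CC)O[C@@H](CC(=O)N(C)OC)c1cc(ccc1OCOC)C(C)(C)C=C
F3 | step 11 | (3S)-1-[2-fluoro-4,6-bis(methoxymethoxy)-3-(3-methylbut-2-en-1-yl)phenyl]-3-[2-(methoxymethoxy)-5-(2-methylbut-3-en-2-yl)phenyl]-3-(triethylsilyloxy)propan-1-one | CC[Si](CC)(CC)O[C@@H](CC(=O)c1c(F)c(CC=C(C)C)c(OCOC)cc1OCOC)c1cc(ccc1OCOC)C(C)(C)C=C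
F4 | step 10 | 2-(methoxymethoxy)-5-(2-methylbut-3-en-2-yl)benzaldehyde | O=Cc1cc(ccc1OCOC)C(C)(C)C=C
F0 | step 3 | none | none
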